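**Retrosynthetic overview**

1. Numbering: ring C = C8–C9–C11–C12–C13–C14; ring D = C13–C14–C15–C16(OAc)–C17–C25–C24; butenolide = C17–C18–C19(=O)–O–C25. The plan rests on one feature: the quaternary C8 with its axial methyl and the C8–C14 bond of trans-fused ring C map onto an exocyclic C8 methylene on the decalin of (+)-sclareolide, which supplies rings A and B with C5, C9 and C10.
2. Ring D is opened first: acetate and silyl ether off, C24=C25 by an intramolecular vinylogous aldol condensation of a C24 aldehyde with the butenolide CH2, and C16–C17 by a NiCl2/CrCl2 coupling of a C16 aldehyde with 4-triflyloxyfuranone. C16 is then fixed by oxidation and oxazaborolidine reduction.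
3. Ring C is opened at C8–C14: hydrogen-atom transfer to the C8 methylene of a decalin dienoate and 6-exo radical closure onto the enoate set C8 and C14.
4. The dienoate comes from a C12 Grignard reagent by copper-catalysed asymmetric allylic alkylation (sets C13) and cross-metathesis with methyl acrylate. C8 is kept as a silyl-protected carbinol until after the metathesis, so that no 1,1-disubstituted alkene is present to ring-close onto the vinyl group; dehydration to the methylene comes last.
5. Order of rings: A and B bought, C in step 10, butenolide attached in step 13, D in step 19.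

Key step: step 10

Remark: (R,Rp)-Taniaphos is (Rp)-1-[(R)-α-(dimethylamino)-2-(diphenylphosphino)benzyl]-2-(diphenylphosphino)ferrocene; its sense of induction (13S) and that of the (S)-oxazaborolidine (16R) are assigned by analogy with simpler substrates, and the antipode would be taken if a trial showed the opposite sense. PMB = 4-methoxybenzyl, TES = triethylsilyl, TBS = tert-butyldimethylsilyl.

**Route**

Step 1
Reactants: 1 (+)-sclareolide
Product: 2 8α,12-dihydroxy-13,14,15,16-tetranorlabdane (tertiary 8α-OH, primary 12-OH on the C9 ethyl arm)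
Conditions: LiAlH4, THF, 0 °C to rt
Reagents that add atoms: none
Why: Hydride reduction of the lactone to the primary/tertiary diol, which touches no stereocentre.

Step 2
Reactants: 2 8α,12-dihydroxy-13,14,15,16-tetranorlabdane
Product: 3 8α,12-bis(triethylsilyloxy)-13,14,15,16-tetranorlabdane
Conditions: TESOTf (3 equiv), 2,6-lutidine, CH2Cl2, −78 to 0 °C
Reagents that add atoms: triethylsilyl trifluoromethanesulfonate, CC[Si](CC)(CC)OS(=O)(=O)C(F)(F)F
Why: Silyl triflate silylation is forceful enough to cap the hindered tertiary C8 hydroxyl, which would otherwise close the tetrahydrofuran (5-exo-tet) as soon as C12 carries a leaving group.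

Step 3
Reactants: 3 8α,12-bis(triethylsilyloxy)-13,14,15,16-tetranorlabdane
Product: 4 8α-(triethylsilyloxy)-13,14,15,16-tetranorlabdan-12-ol
Conditions: PPTS (cat.), MeOH/CH2Cl2, 0 °C
Reagents that add atoms: none
Why: Acid-catalysed methanolysis of silyl ethers is governed by sterics, so the primary triethylsilyl ether should be cleaved well before the tertiary one.

Step 4
Reactants: 4 8α-(triethylsilyloxy)-13,14,15,16-tetranorlabdan-12-ol
Product: 5 12-bromo-8α-(triethylsilyloxy)-13,14,15,16-tetranorlabdane
Conditions: CBr4, PPh3, 2,6-lutidine, CH2Cl2, 0 °C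
Reagents that add atoms: carbon tetrabromide, BrC(Br)(Br)Br
Why: Appel bromination, an SN2 displacement of the oxyphosphonium ion at the unhindered primary C12 under buffered conditions that leave the tertiary silyl ether intact.

Step 5
Reactants: 6 (E)-1,4-dibromobut-2-ene (3 equiv); 7 4-methoxybenzyl alcohol
Product: 8 (E)-1-bromo-4-(4-methoxybenzyloxy)but-2-ene
Conditions: NaH, THF, 0 °C to rt
Reagents that add atoms: none
Why: Williamson ether synthesis on a reactive allylic bromide, in which the excess of dibromide suppresses double substitution and the E geometry is kept.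

Step 6
Reactants: 5 12-bromo-8α-(triethylsilyloxy)-13,14,15,16-tetranorlabdane; 8 (E)-1-bromo-4-(4-methoxybenzyloxy)but-2-ene
Product: 10 (13S)-vinyl PMB ether (decalin with C8α-OTES whose C9 arm is CH2CH2–CH(CH2OPMB)–CH=CH2), via Grignard reagent 9 (not isolated)
Conditions: Mg, Et2O, reflux; then 8, CuBr·SMe2 (5 mol%), (R,Rp)-Taniaphos (6 mol%), CH2Cl2, −78 °C, slow addition
Reagents that add atoms: none
Why: Copper-catalysed asymmetric allylic alkylation (SN2′) of a primary alkyl Grignard reagent with a 4-alkoxybut-2-enyl bromide, a substrate class on which the CuBr·SMe2/Taniaphos system is established, forms C12–C13 at the γ-carbon while the ligand selects the alkene face so that C13 is S.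

Step 7
Reactants: 10 (13S)-vinyl PMB ether; 11 methyl acrylate (10 equiv)
Product: 12 methyl (E)-enoate with C8α-OTES (C9 arm CH2CH2–CH(CH2OPMB)–CH=CH–CO2Me, 13S)
Conditions: second-generation Hoveyda–Grubbs catalyst (5 mol%), CH2Cl2, 40 °C
Reagents that add atoms: none
Why: Olefin cross-metathesis of a terminal alkene with an acrylate gives the E-enoate, and because C8 is still a saturated silyloxy carbon the vinyl group is the only alkene, so ring-closing metathesis onto a C8 methylene cannot compete.

Step 8
Reactants: 12 methyl (E)-enoate with C8α-OTES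
Product: 13 methyl (E)-enoate with free tertiary 8α-OH
Conditions: HF·pyridine, pyridine, THF, 0 °C to rt
Reagents that add atoms: none
Why: Fluoride-driven cleavage of the silyl ether under weakly acidic conditions that leave the PMB ether, the methyl ester and the base-sensitive allylic C13 stereocentre untouched.

Step 9
Reactants: 13 methyl (E)-enoate with free tertiary 8α-OH
Product: 14 exocyclic-methylene dienoate (C8=CH2 decalin with the (13S) C9 arm CH2CH2–CH(CH2OPMB)–CH=CH–CO2Me)
Conditions: SOCl2, pyridine, CH2Cl2, −78 °C; chromatography on AgNO3-impregnated silica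
Reagents that add atoms: none
Why: Dehydration through the chlorosulfite (E2): the equatorial C8–O bond has no antiperiplanar ring hydrogen, so elimination into the axial methyl group to the exocyclic alkene should dominate, and ring-alkene isomers are removed on the silver-loaded silica.

Step 10
Reactants: 14 exocyclic-methylene dienoate
Product: 15 tricyclic ester (trans-fused ring C; C8 methyl β axial, C13 CH2OPMB α equatorial, C14 CH2CO2Me β equatorial, H14 α)
Conditions: Fe(acac)3 (30 mol%), PhSiH3 (2.5 equiv), EtOH/(CH2OH)2 5:1, THF co-solvent, 60 °C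
Reagents that add atoms: none
Why: The iron hydride formed from Fe(acac)3 and PhSiH3 transfers a hydrogen atom to the terminal carbon of the 1,1-disubstituted C8 methylene, which creates the C8 methyl and a tertiary C8 radical; this nucleophilic radical adds to C14, the β-carbon of the enoate, and the α-ester radical at C15 is reduced by divalent iron and protonated by ethanol. The closest known reaction type is the MHAT-initiated reductive olefin coupling (radical conjugate addition of Giese type) in its intramolecular form. Ring C (C8–C9–C11–C12–C13–C14) closes in the 6-exo-trig mode. C8 is set by a chair transition state in which the new bond forms on the α face, equatorial on ring B and away from the axial C10 methyl, so the C8 methyl ends axial (β) and the ring fusion trans; C14 is set by the same chair, in which the C13 CH2OPMB group and the enoate arm are both equatorial, so H14 is α and trans to H13. The step needs hydrogen-atom transfer to the methylene in preference to the enoate and cyclisation faster than reduction of the tertiary radical: the iron hydride prefers the electron-neutral alkene, and the tether places the electron-poor C14 in 6-exo reach of C8. Any ring-B alkene isomer with a C7=C8 double bond carried over from step 9 would give the same C8 radical.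

Step 11
Reactants: 15 tricyclic ester
Product: 16 tricyclic C16 aldehyde (C14–CH2–CHO)
Conditions: i-Bu2AlH (1.1 equiv), CH2Cl2, −78 °C; MeOH, aqueous potassium sodium tartrate
Reagents that add atoms: none
Why: Partial reduction of the ester, in which the aluminium hemiacetal is stable at −78 °C and releases the aldehyde only on work-up, while the PMB ether is inert.

Step 12
Reactants: 17 tetronic acid
Product: 18 4-(trifluoromethylsulfonyloxy)furan-2(5H)-one
Conditions: Tf2O, i-Pr2NEt, CH2Cl2, −78 °C
Reagents that add atoms: trifluoromethanesulfonic anhydride, O=S(=O)(OS(=O)(=O)C(F)(F)F)C(F)(F)F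
Why: O-Sulfonylation of the enol of a vinylogous acid gives the vinyl triflate.

Step 13
Reactants: 16 tricyclic C16 aldehyde; 18 4-(trifluoromethylsulfonyloxy)furan-2(5H)-one (2 equiv)
Product: 19 C16 carbinol as both epimers (C15H2–C16H(OH) bonded to C4 of the furan-2(5H)-one, which is C17)
Conditions: CrCl2 (6 equiv), NiCl2 (2 mol%), degassed DMF, rt
Reagents that add atoms: none
Why: Nozaki–Hiyama–Kishi coupling, in which zerovalent nickel inserts into the vinyl triflate and transmetalation gives a non-basic alkenyl species of trivalent chromium that adds only to the aldehyde; C16 is expected as an epimer mixture that steps 14 and 15 converge.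

Step 14
Reactants: 19 C16 carbinol as both epimers
Product: 20 C16 ketone (4-acylbutenolide)
Conditions: Dess–Martin periodinane, NaHCO3, CH2Cl2, 0 °C to rt
Reagents that add atoms: none
Why: Dess–Martin oxidation of the secondary allylic alcohol under buffered, non-basic conditions merges both C16 epimers into one ketone, which is used at once.

Step 15
Reactants: 20 C16 ketone
Product: 21 (16R)-alcohol
Conditions: (S)-2-methyl-CBS-oxazaborolidine (0.5 equiv), catecholborane, toluene, −78 °C
Reagents that add atoms: none
Why: Corey–Bakshi–Shibata reduction, 1,2-selective for conjugated ketones, in which the ketone binds with the butenolide as the large group and the C15 methylene as the small one, so that hydride is delivered under reagent control to the face that gives 16R.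

Step 16
Reactants: 21 (16R)-alcohol
Product: 22 (16R)-tert-butyldimethylsilyl ether
Conditions: TBSOTf, 2,6-lutidine, CH2Cl2, −78 °C
Reagents that add atoms: tert-butyldimethylsilyl trifluoromethanesulfonate, CC(C)(C)[Si](C)(C)OS(=O)(=O)C(F)(F)F
Why: Silylation with a silyl triflate and a hindered weak base that at low temperature neither enolises the butenolide nor cleaves the PMB ether; a silyl ether is chosen over the final acetate because it cannot ionise at C16 during step 19.

Step 17
Reactants: 22 (16R)-tert-butyldimethylsilyl ether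
Product: 23 C24 primary alcohol
Conditions: DDQ, CH2Cl2/pH 7 buffer, 0 °C
Reagents that add atoms: none
Why: Oxidative cleavage of the PMB ether by DDQ (hydride abstraction at the electron-rich benzylic position, then hydrolysis) is orthogonal to the silyl ether and the electron-poor butenolide.

Step 18
Reactants: 23 C24 primary alcohol
Product: 24 C24 aldehyde
Conditions: Dess–Martin periodinane, NaHCO3, CH2Cl2, 0 °C to rt
Reagents that add atoms: none
Why: Dess–Martin oxidation under buffered conditions; the formyl group sits equatorial on ring C, the more stable C13 configuration, so epimerisation is not a threat.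

Step 19
Reactants: 24 C24 aldehyde
Product: 27 pentacyclic (16R)-silyl ether (ring D closed; C24=C25 alkylidene butenolide), via silyloxyfuran aldehyde 25 (not isolated), via silylated aldol adduct 26 (not isolated)
Conditions: TBSOTf (1.5 equiv), Et3N (3 equiv), CH2Cl2, −78 to 0 °C; then DBU, rt
Reagents that add atoms: none
Why: Intramolecular vinylogous aldol condensation: soft enolisation gives the 2-silyloxyfuran, whose C25 (the γ-carbon, the most nucleophilic site) adds to the silyl-activated C24 aldehyde in a Mukaiyama-type closure of the seven-membered ring D, and DBU then removes the acidic C25 proton and expels silanolate (E1cB) to give the C24=C25 alkene, whose geometry is dictated by the ring.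

Step 20
Reactants: 27 pentacyclic (16R)-silyl ether
Product: 28 pentacyclic (16R)-alcohol
Conditions: HF·pyridine, THF, 0 °C to rt
Reagents that add atoms: none
Why: Acidic fluoride desilylation avoids basic fluoride sources that could attack the alkylidene butenolide.

Step 21
Reactants: 28 pentacyclic (16R)-alcohol
Product: 29 CNP0193439.1
Conditions: Ac2O, pyridine, DMAP (cat.), CH2Cl2, rt
Reagents that add atoms: acetic anhydride, CC(=O)OC(C)=O
Why: DMAP-catalysed acylation of the secondary alcohol proceeds with retention at C16.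

**Compound list**

1 | (+)-sclareolide | O=C1C[C@H]2[C@](C)(O1)CC[C@H]1C(C)(C)CCC[C@]21C | starting material
2 | 8α,12-dihydroxy-13,14,15,16-tetranorlabdane | OCC[C@H]1[C@](C)(O)CC[C@H]2C(C)(C)CCC[C@]12C | intermediate
3 | 8α,12-bis(triethylsilyloxy)-13,14,15,16-tetranorlabdane | CC[Si](CC)(CC)OCC[C@H]1[C@](C)(O[Si](CC)(CC)CC)CC[C@H]2C(C)(C)CCC[C@]12C | intermediate
4 | 8α-(triethylsilyloxy)-13,14,15,16-tetranorlabdan-12-ol | OCC[C@H]1[C@](C)(O[Si](CC)(CC)CC)CC[C@H]2C(C)(C)CCC[C@]12C | intermediate
5 | 12-bromo-8α-(triethylsilyloxy)-13,14,15,16-tetranorlabdane | BrCC[C@H]1[C@](C)(O[Si](CC)(CC)CC)CC[C@H]2C(C)(C)CCC[C@]12C | intermediate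
6 | (E)-1,4-dibromobut-2-ene | BrC/C=C/CBr | starting material
7 | 4-methoxybenzyl alcohol | COc1ccc(CO)cc1 | starting material
8 | (E)-1-bromo-4-(4-methoxybenzyloxy)but-2-ene | COc1ccc(COC/C=C/CBr)cc1 | intermediate
9 | 8α-(triethylsilyloxy)-13,14,15,16-tetranorlabdan-12-ylmagnesium bromide (not isolated) | Br[Mg]CC[C@H]1[C@](C)(O[Si](CC)(CC)CC)CC[C@H]2C(C)(C)CCC[C@]12C | intermediate
10 | (13S)-vinyl PMB ether with C8α-OTES | C=C[C@@H](COCc1ccc(OC)cc1)CC[C@H]1[C@](C)(O[Si](CC)(CC)CC)CC[C@H]2C(C)(C)CCC[C@]12C | intermediate
11 | methyl acrylate | C=CC(=O)OC | starting material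
12 | methyl (E)-enoate with C8α-OTES (13S) | COC(=O)/C=C/[C@@H](COCc1ccc(OC)cc1)CC[C@H]1[C@](C)(O[Si](CC)(CC)CC)CC[C@H]2C(C)(C)CCC[C@]12C | intermediate
13 | methyl (E)-enoate with free tertiary 8α-OH (13S) | COC(=O)/C=C/[C@@H](COCc1ccc(OC)cc1)CC[C@H]1[C@](C)(O)CC[C@H]2C(C)(C)CCC[C@]12C | intermediate
14 | exocyclic-methylene dienoate, key precursor (13S) | COC(=O)/C=C/[C@@H](COCc1ccc(OC)cc1)CC[C@H]1C(=C)CC[C@H]2C(C)(C)CCC[C@]12C | intermediate
15 | tricyclic ester, key product (C8 methyl β, C13 CH2OPMB α, C14 CH2CO2Me β) | COC(=O)C[C@@H]2[C@@H](COCc1ccc(OC)cc1)CC[C@H]1[C@@]2(C)CC[C@H]2C(C)(C)CCC[C@]12C | intermediate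
16 | tricyclic C16 aldehyde | O=CC[C@@H]2[C@@H](COCc1ccc(OC)cc1)CC[C@H]1[C@@]2(C)CC[C@H]2C(C)(C)CCC[C@]12C | intermediate
17 | tetronic acid (4-hydroxyfuran-2(5H)-one) | OC1=CC(=O)OC1 | starting material
18 | 4-(trifluoromethylsulfonyloxy)furan-2(5H)-one | O=C1C=C(OS(=O)(=O)C(F)(F)F)CO1 | intermediate
19 | C16 carbinol, both epimers | OC(C3=CC(=O)OC3)C[C@@H]2[C@@H](COCc1ccc(OC)cc1)CC[C@H]1[C@@]2(C)CC[C@H]2C(C)(C)CCC[C@]12C | intermediate
20 | C16 ketone (4-acylbutenolide) | O=C(C3=CC(=O)OC3)C[C@@H]2[C@@H](COCc1ccc(OC)cc1)CC[C@H]1[C@@]2(C)CC[C@H]2C(C)(C)CCC[C@]12C | intermediate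
21 | (16R)-alcohol | O[C@@H](C3=CC(=O)OC3)C[C@@H]2[C@@H](COCc1ccc(OC)cc1)CC[C@H]1[C@@]2(C)CC[C@H]2C(C)(C)CCC[C@]12C | intermediate
22 | (16R)-tert-butyldimethylsilyl ether | CC(C)(C)[Si](C)(C)O[C@@H](C3=CC(=O)OC3)C[C@@H]2[C@@H](COCc1ccc(OC)cc1)CC[C@H]1[C@@]2(C)CC[C@H]2C(C)(C)CCC[C@]12C | intermediate
23 | C24 primary alcohol | CC(C)(C)[Si](C)(C)O[C@@H](C3=CC(=O)OC3)C[C@@H]2[C@@H](CO)CC[C@H]1[C@@]2(C)CC[C@H]2C(C)(C)CCC[C@]12C | intermediate
24 | C24 aldehyde | CC(C)(C)[Si](C)(C)O[C@@H](C3=CC(=O)OC3)C[C@@H]2[C@@H](C=O)CC[C@H]1[C@@]2(C)CC[C@H]2C(C)(C)CCC[C@]12C | intermediate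
25 | 2-(tert-butyldimethylsilyloxy)furan aldehyde (not isolated) | CC(C)(C)[Si](C)(C)O[C@@H](c3coc(O[Si](C)(C)C(C)(C)C)c3)C[C@@H]2[C@@H](C=O)CC[C@H]1[C@@]2(C)CC[C@H]2C(C)(C)CCC[C@]12C | intermediate
26 | ring-D aldol adduct with C24-OTBS, C24/C25 epimers (not isolated) | CC(C)(C)[Si](C)(C)O[C@@H]1C[C@@H]2[C@@H](C(O[Si](C)(C)C(C)(C)C)C3OC(=O)C=C31)CC[C@H]1[C@@]2(C)CC[C@H]2C(C)(C)CCC[C@]12C | intermediate
27 | pentacyclic (16R)-silyl ether | CC(C)(C)[Si](C)(C)O[C@@H]1C[C@@H]2[C@@H](C=C3OC(=O)C=C31)CC[C@H]1[C@@]2(C)CC[C@H]2C(C)(C)CCC[C@]12C | intermediate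
28 | pentacyclic (16R)-alcohol | O[C@@H]1C[C@@H]2[C@@H](C=C3OC(=O)C=C31)CC[C@H]1[C@@]2(C)CC[C@H]2C(C)(C)CCC[C@]12C | intermediate
29 | CNP0193439.1 | CC(=O)O[C@@H]1C[C@@H]2[C@@H](C=C3OC(=O)C=C31)CC[C@H]1[C@@]2(C)CC[C@H]2C(C)(C)CCC[C@]12C | target

**Step count**

Total: 21 steps. Longest linear sequence: 19 steps (steps 1–4, 6–11, 13–21, from sclareolide).

**Steps most likely to fail**

Step 10. The tertiary radical may be reduced to the C8–H alkane before it cyclises, hydrogen-atom transfer may go to the enoate, or the ring may close through a non-chair arrangement and give the cis-fused or C14-epimeric ester. The fallback sets out from tertiary alcohol 13, so step 9 is not needed. Acylation with methyl chlorooxoacetate (Et3N, DMAP, CH2Cl2) should give the methyl oxalate F1, and one equivalent of aqueous CsOH in THF the cesium oxalate F2. Visible-light photoredox catalysis (Ir[dF(CF3)ppy]2(dtbbpy)PF6, blue light, DME/DMF, water) oxidises the oxalate; loss of two molecules of CO2 gives the same tertiary C8 radical without any metal hydride, and 6-exo addition to the enoate followed by reduction and protonation comes back to the route at 15. This is the known radical conjugate addition of oxalates derived from tertiary alcohols.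

Step 19. Silylation of the aldehyde enol may compete with silylation of the butenolide and consume the electrophile, the furan may close through C18 instead of C25, or the elimination may stall. The fallback sets out from 24. Acetalisation (HC(OMe)3, PPTS, MeOH) should give the dimethyl acetal F3, which cannot enolise. TIPSOTf/Et3N then converts the butenolide into the isolable 2-(triisopropylsilyloxy)furan F4. BF3·OEt2 at −78 °C ionises the acetal and C25 of the furan adds to the oxocarbenium ion (vinylogous Mukaiyama addition to an acetal), giving the ring-D C24 methyl ether F5. DBU in warm toluene eliminates methanol by the E1cB path and comes back to the route at 27.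

Step 15. Facial discrimination may be poor because the two ketone substituents differ too little or the catalyst is mismatched with C14, or conjugate reduction of the electron-poor ene-dione may intervene. The fallback sets out from the epimer mixture 19 and skips steps 14 and 15. Chromatography separates 21 from the (16S)-alcohol F6. Mitsunobu reaction of F6 (4-nitrobenzoic acid, PPh3, DIAD, THF) inverts C16 to the (16R)-4-nitrobenzoate F7, and brief methanolysis (K2CO3, MeOH, 0 °C) comes back to the route at 21.

**Further compounds**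

F1 | step 10 | methyl oxalate of tertiary alcohol 13 | COC(=O)/C=C/[C@@H](COCc1ccc(OC)cc1)CC[C@H]1[C@](C)(OC(=O)C(=O)OC)CC[C@H]2C(C)(C)CCC[C@]12C
F2 | step 10 | cesium oxalate of tertiary alcohol 13 | COC(=O)/C=C/[C@@H](COCc1ccc(OC)cc1)CC[C@H]1[C@](C)(OC(=O)C(=O)[O-])CC[C@H]2C(C)(C)CCC[C@]12C.[Cs+]
F3 | step 19 | C24 dimethyl acetal of 24 | CC(C)(C)[Si](C)(C)O[C@@H](C3=CC(=O)OC3)C[C@@H]2[C@@H](C(OC)OC)CC[C@H]1[C@@]2(C)CC[C@H]2C(C)(C)CCC[C@]12C
F4 | step 19 | 2-(triisopropylsilyloxy)furan dimethyl acetal | CC(C)(C)[Si](C)(C)O[C@@H](c3coc(O[Si](C(C)C)(C(C)C)C(C)C)c3)C[C@@H]2[C@@H](C(OC)OC)CC[C@H]1[C@@]2(C)CC[C@H]2C(C)(C)CCC[C@]12C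
F5 | step 19 | ring-D C24 methyl ether, C24/C25 epimers | CC(C)(C)[Si](C)(C)O[C@@H]1C[C@@H]2[C@@H](C(OC)C3OC(=O)C=C31)CC[C@H]1[C@@]2(C)CC[C@H]2C(C)(C)CCC[C@]12C
F6 | step 15 | (16S)-alcohol | O[C@H](C3=CC(=O)OC3)C[C@@H]2[C@@H](COCc1ccc(OC)cc1)CC[C@H]1[C@@]2(C)CC[C@H]2C(C)(C)CCC[C@]12C
F7 | step 15 | (16R)-4-nitrobenzoate | O=C(O[C@@H](C3=CC(=O)OC3)C[C@@H]2[C@@H](COCc1ccc(OC)cc1)CC[C@H]1[C@@]2(C)CC[C@H]2C(C)(C)CCC[C@]12C)c1ccc([N+](=O)[O-])cc1
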